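**Retrosynthetic overview**
- Target ⇐ global O-debenzylation of its (2R,3S) penta-O-benzyl ether.
- Flavanone C-ring (O1–C2 bond, formed last) ⇐ enantioselective organocatalytic 6-endo oxa-Michael cyclisation of a 2'-hydroxy-α-aryl chalcone; the catalyst sets C2, equilibration to 2,3-trans sets C3.
- Hydroxychalcone ⇐ chelation-controlled ortho-debenzylation, after Knoevenagel condensation of a deoxybenzoin with 4-(benzyloxy)benzaldehyde.
- Deoxybenzoin ⇐ Pd α-arylation (aryl–CH2 bond) of tris(benzyloxy)acetophenone with a 3'-bromoflavone.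
- Flavone ring (formed first) ⇐ one-pot aldol/oxidative cyclisation of a 2'-hydroxyacetophenone with 4-(benzyloxy)-3-bromobenzaldehyde.

Assumption: the achiral benzyl-protected building blocks 1, 2, 5 and 7 are bought as catalogue compounds.

**Step 1**
Reactants: 1 1-[2,4-bis(benzyloxy)-6-hydroxyphenyl]ethan-1-one; 2 4-(benzyloxy)-3-bromobenzaldehyde
Product: 4 5,7-bis(benzyloxy)-2-[4-(benzyloxy)-3-bromophenyl]-4H-chromen-4-one, via 2'-hydroxychalcone 3 (not isolated)
Conditions: pyrrolidine (0.5 equiv), I2 (10 mol%), DMSO, 140 °C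
Reagents that add atoms: none
Why: Domino Claisen–Schmidt condensation followed by iodine/DMSO oxidative cyclisation (oxa-Michael, α-iodination, HI loss, DMSO regenerating I2) builds the flavone ring in one flask, and the aryl bromide and benzyl ethers are inert.

**Step 2**
Reactants: 4 5,7-bis(benzyloxy)-2-[4-(benzyloxy)-3-bromophenyl]-4H-chromen-4-one; 5 1-[2,4,6-tris(benzyloxy)phenyl]ethan-1-one
Product: 6 2-{2-(benzyloxy)-5-[5,7-bis(benzyloxy)-4-oxo-4H-chromen-2-yl]phenyl}-1-[2,4,6-tris(benzyloxy)phenyl]ethan-1-one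
Conditions: Pd2(dba)3 (2.5 mol%), XPhos (6 mol%), K3PO4 (2.5 equiv), 5 (1.3 equiv), toluene, 90 °C
Reagents that add atoms: none
Why: Pd-catalysed ketone α-arylation (Buchwald–Hartwig type: oxidative addition into C–Br, enolate binding, reductive elimination) forms the aryl–CH2 bond, the weak base K3PO4 spares the flavone, and the bulky ligand with excess ketone keeps it to monoarylation.

**Step 3**
Reactants: 6 2-{2-(benzyloxy)-5-[5,7-bis(benzyloxy)-4-oxo-4H-chromen-2-yl]phenyl}-1-[2,4,6-tris(benzyloxy)phenyl]ethan-1-one; 7 4-(benzyloxy)benzaldehyde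
Product: 8 (E)-2-{2-(benzyloxy)-5-[5,7-bis(benzyloxy)-4-oxo-4H-chromen-2-yl]phenyl}-3-[4-(benzyloxy)phenyl]-1-[2,4,6-tris(benzyloxy)phenyl]prop-2-en-1-one
Conditions: piperidine (0.3 equiv), AcOH (0.3 equiv), 7 (1.5 equiv), toluene, reflux, Dean–Stark
Reagents that add atoms: none
Why: Knoevenagel condensation of the doubly activated benzylic methylene with the iminium-activated aldehyde, driven by azeotropic water removal, gives the E α-aryl chalcone, which cannot cyclise because every phenol is still benzylated.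

**Step 4**
Reactants: 8 (E)-2-{2-(benzyloxy)-5-[5,7-bis(benzyloxy)-4-oxo-4H-chromen-2-yl]phenyl}-3-[4-(benzyloxy)phenyl]-1-[2,4,6-tris(benzyloxy)phenyl]prop-2-en-1-one
Product: 9 (E)-1-[2,4-bis(benzyloxy)-6-hydroxyphenyl]-2-{2-(benzyloxy)-5-[7-(benzyloxy)-5-hydroxy-4-oxo-4H-chromen-2-yl]phenyl}-3-[4-(benzyloxy)phenyl]prop-2-en-1-one
Conditions: BCl3 (2.2 equiv), CH2Cl2, −78 °C, 30 min; MeOH, then cold pH 7 buffer
Reagents that add atoms: none
Why: Chelation-controlled Lewis-acid dealkylation, in which BCl3 bound to each carbonyl cleaves only the benzyl ether held in a six-membered chelate (one ortho ether of the aryl ketone and the flavone 5-ether), the resulting dichloroboronate blocks a second cleavage, and the cold non-basic work-up leaves the hydroxychalcone uncyclised.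

**Step 5**
Reactants: 9 (E)-1-[2,4-bis(benzyloxy)-6-hydroxyphenyl]-2-{2-(benzyloxy)-5-[7-(benzyloxy)-5-hydroxy-4-oxo-4H-chromen-2-yl]phenyl}-3-[4-(benzyloxy)phenyl]prop-2-en-1-one
Product: 11 (2R,3S)-5,7-bis(benzyloxy)-3-{2-(benzyloxy)-5-[7-(benzyloxy)-5-hydroxy-4-oxo-4H-chromen-2-yl]phenyl}-2-[4-(benzyloxy)phenyl]-2,3-dihydro-4H-chromen-4-one (2,3-trans), via 2,3-cis epimer 10 (not isolated)
Conditions: N-[3,5-bis(trifluoromethyl)phenyl]squaramide of the quinine- or quinidine-derived 9-epi-amine (10 mol%; the pseudo-enantiomer that gives 2R), toluene/CH2Cl2 4:1, −20 °C, 48–72 h; filter through silica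
Reagents that add atoms: none
Why: Proposed new method: the quinuclidine nitrogen deprotonates the chelated 2'-OH while the squaramide N–H pair binds the enone carbonyl, so the phenoxide adds 6-endo-trig to one face of the β-carbon inside the chiral ion pair (C2 set as R by the catalyst, either alkene geometry giving the same benzylic enolate), and the enolate is protonated and any cis epimer 10 equilibrated at the acidic C3–H by the same amine to the diequatorial 2,3-trans isomer (C3 set as S); the closest known reaction is the cinchona thiourea-catalysed enantioselective oxa-Michael cyclisation of 2'-hydroxyaryl alkylidene β-ketoesters to 3-carboxyflavanones, which has not been shown for α-aryl (deoxybenzoin-derived) chalcones.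

**Step 6**
Reactants: 11 (2R,3S)-5,7-bis(benzyloxy)-3-{2-(benzyloxy)-5-[7-(benzyloxy)-5-hydroxy-4-oxo-4H-chromen-2-yl]phenyl}-2-[4-(benzyloxy)phenyl]-2,3-dihydro-4H-chromen-4-one
Product: 12 (2R,3S)-5,7-dihydroxy-3-[2-hydroxy-5-(5,7-dihydroxy-4-oxo-4H-chromen-2-yl)phenyl]-2-(4-hydroxyphenyl)-2,3-dihydro-4H-chromen-4-one (target)
Conditions: H2 (1 atm), 10% Pd/C, EtOAc/MeOH 1:1, rt, stopped at full debenzylation
Reagents that add atoms: none
Why: Neutral Pd-catalysed hydrogenolysis of the five aryl benzyl ethers frees the phenols without acid or base, so the epimerisable C3 and the ring-opening-prone C2 are untouched, and mild conditions keep the flavone C=C and the benzylic C2–O bond.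

**Compound list**
1 | 1-[2,4-bis(benzyloxy)-6-hydroxyphenyl]ethan-1-one | CC(=O)c1c(O)cc(OCc2ccccc2)cc1OCc1ccccc1 | starting material
2 | 4-(benzyloxy)-3-bromobenzaldehyde | O=Cc1ccc(OCc2ccccc2)c(Br)c1 | starting material
3 | (E)-1-[2,4-bis(benzyloxy)-6-hydroxyphenyl]-3-[4-(benzyloxy)-3-bromophenyl]prop-2-en-1-one (2'-hydroxychalcone) | O=C(/C=C/c1ccc(OCc2ccccc2)c(Br)c1)c1c(O)cc(OCc2ccccc2)cc1OCc1ccccc1 | intermediate
4 | 5,7-bis(benzyloxy)-2-[4-(benzyloxy)-3-bromophenyl]-4H-chromen-4-one | O=c1cc(-c2ccc(OCc3ccccc3)c(Br)c2)oc2cc(OCc3ccccc3)cc(OCc3ccccc3)c12 | intermediate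
5 | 1-[2,4,6-tris(benzyloxy)phenyl]ethan-1-one | CC(=O)c1c(OCc2ccccc2)cc(OCc2ccccc2)cc1OCc1ccccc1 | starting material
6 | 2-{2-(benzyloxy)-5-[5,7-bis(benzyloxy)-4-oxo-4H-chromen-2-yl]phenyl}-1-[2,4,6-tris(benzyloxy)phenyl]ethan-1-one | O=C(Cc1cc(-c2cc(=O)c3c(OCc4ccccc4)cc(OCc4ccccc4)cc3o2)ccc1OCc1ccccc1)c1c(OCc2ccccc2)cc(OCc2ccccc2)cc1OCc1ccccc1 | intermediate
7 | 4-(benzyloxy)benzaldehyde | O=Cc1ccc(OCc2ccccc2)cc1 | starting material
8 | (E)-2-{2-(benzyloxy)-5-[5,7-bis(benzyloxy)-4-oxo-4H-chromen-2-yl]phenyl}-3-[4-(benzyloxy)phenyl]-1-[2,4,6-tris(benzyloxy)phenyl]prop-2-en-1-one | O=C(/C(=C/c1ccc(OCc2ccccc2)cc1)c1cc(-c2cc(=O)c3c(OCc4ccccc4)cc(OCc4ccccc4)cc3o2)ccc1OCc1ccccc1)c1c(OCc2ccccc2)cc(OCc2ccccc2)cc1OCc1ccccc1 | intermediate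
9 | (E)-1-[2,4-bis(benzyloxy)-6-hydroxyphenyl]-2-{2-(benzyloxy)-5-[7-(benzyloxy)-5-hydroxy-4-oxo-4H-chromen-2-yl]phenyl}-3-[4-(benzyloxy)phenyl]prop-2-en-1-one | O=C(/C(=C/c1ccc(OCc2ccccc2)cc1)c1cc(-c2cc(=O)c3c(O)cc(OCc4ccccc4)cc3o2)ccc1OCc1ccccc1)c1c(O)cc(OCc2ccccc2)cc1OCc1ccccc1 | intermediate
10 | (2R,3R)-5,7-bis(benzyloxy)-3-{2-(benzyloxy)-5-[7-(benzyloxy)-5-hydroxy-4-oxo-4H-chromen-2-yl]phenyl}-2-[4-(benzyloxy)phenyl]-2,3-dihydro-4H-chromen-4-one (2,3-cis epimer) | O=C1c2c(OCc3ccccc3)cc(OCc3ccccc3)cc2O[C@@H](c2ccc(OCc3ccccc3)cc2)[C@H]1c1cc(-c2cc(=O)c3c(O)cc(OCc4ccccc4)cc3o2)ccc1OCc1ccccc1 | intermediate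
11 | (2R,3S)-5,7-bis(benzyloxy)-3-{2-(benzyloxy)-5-[7-(benzyloxy)-5-hydroxy-4-oxo-4H-chromen-2-yl]phenyl}-2-[4-(benzyloxy)phenyl]-2,3-dihydro-4H-chromen-4-one (2,3-trans) | O=C1c2c(OCc3ccccc3)cc(OCc3ccccc3)cc2O[C@@H](c2ccc(OCc3ccccc3)cc2)[C@@H]1c1cc(-c2cc(=O)c3c(O)cc(OCc4ccccc4)cc3o2)ccc1OCc1ccccc1 | intermediate
12 | (2R,3S)-5,7-dihydroxy-3-[2-hydroxy-5-(5,7-dihydroxy-4-oxo-4H-chromen-2-yl)phenyl]-2-(4-hydroxyphenyl)-2,3-dihydro-4H-chromen-4-one (2,3-trans) | O=C1c2c(O)cc(O)cc2O[C@@H](c2ccc(O)cc2)[C@@H]1c1cc(-c2cc(=O)c3c(O)cc(O)cc3o2)ccc1O | target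

**Total step count:** 6
**Longest linear sequence:** 6 steps (1 and 2 to 12; 5 and 7 are purchased)

**Three steps most likely to fail**

Step 3 (Knoevenagel condensation). The ketone of 6 is flanked by two ortho benzyloxy groups and the aldehyde is electron-rich, so the condensation may stall, and the secondary amine can attack the flavone on long heating. The fallback sets out from 6. It is deprotonated with LiHMDS (THF, −78 °C) and the lithium enolate is added to 7 to give the β-hydroxy ketone aldol adduct F1 as a diastereomer mixture. Acid-catalysed E1 dehydration through the 4-benzyloxybenzylic cation (cat. TsOH, toluene, 60 °C) then comes back to the route at 8.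

Step 5 (the proposed new organocatalytic oxa-Michael cyclisation). The twisted, trisubstituted acceptor may react slowly, and the enantioselectivity may be modest because only one carbonyl binds the squaramide. The ee can also erode by retro-oxa-Michael through the acidic C3–H if the catalyst is left in contact. The sense of induction cannot be predicted for a new substrate class and must be proven (ECD or X-ray). The fallback uses known chemistry and sets out from 6. The same chelation-controlled BCl3 cleavage (CH2Cl2, −78 °C) gives the 2'-hydroxy deoxybenzoin F2. DMF dimethyl acetal (toluene, 90 °C) closes it to the isoflavone F3. The established Pd(II)/t-BuPyOx-catalysed asymmetric conjugate addition of an arylboronic acid to a chromone, here 4-(benzyloxy)phenylboronic acid adding to C2 of F3, sets C2; the ligand enantiomer that gives 2R is chosen. Protonation and equilibration at C3 to the trans isomer then come back to the route at 11.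

Step 6 (hydrogenolysis). Five benzyl ethers must fall while the benzylic C2–O1 bond (which would give a dihydrochalcone), the flavone C2=C3 bond and the aryl ketone survive; over-reduction or incomplete cleavage are the risks. The fallback sets out from 11 and is non-reductive: BCl3 with pentamethylbenzene as cation scavenger (CH2Cl2, −78 °C, methanol quench) removes all benzyl groups and arrives directly at 12. No new compound is made on the way (F0).

**Further compounds**
F1 | step 3 | 2-{2-(benzyloxy)-5-[5,7-bis(benzyloxy)-4-oxo-4H-chromen-2-yl]phenyl}-3-[4-(benzyloxy)phenyl]-3-hydroxy-1-[2,4,6-tris(benzyloxy)phenyl]propan-1-one (racemic syn/anti mixture, stereocentres undefined) | O=C(C(C(O)c1ccc(OCc2ccccc2)cc1)c1cc(-c2cc(=O)c3c(OCc4ccccc4)cc(OCc4ccccc4)cc3o2)ccc1OCc1ccccc1)c1c(OCc2ccccc2)cc(OCc2ccccc2)cc1OCc1ccccc1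
F2 | step 5 | 1-[2,4-bis(benzyloxy)-6-hydroxyphenyl]-2-{2-(benzyloxy)-5-[7-(benzyloxy)-5-hydroxy-4-oxo-4H-chromen-2-yl]phenyl}ethan-1-one | O=C(Cc1cc(-c2cc(=O)c3c(O)cc(OCc4ccccc4)cc3o2)ccc1OCc1ccccc1)c1c(O)cc(OCc2ccccc2)cc1OCc1ccccc1
F3 | step 5 | 5,7-bis(benzyloxy)-3-{2-(benzyloxy)-5-[7-(benzyloxy)-5-hydroxy-4-oxo-4H-chromen-2-yl]phenyl}-4H-chromen-4-one | O=c1c(-c2cc(-c3cc(=O)c4c(O)cc(OCc5ccccc5)cc4o3)ccc2OCc2ccccc2)coc2cc(OCc3ccccc3)cc(OCc3ccccc3)c12
F0 | step 6 | none | none
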